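**Retrosynthetic overview**

1. Target 23 comes from O-acetylation of the (2S)-allylic alcohol 22.
2. 22 is cut at C1–C2. C1 is the CH2 on C3 of furan ring A, next to carbinol C2, so ring A plus C1 can be brought in as the non-aromatic exo-methylene isomer 21 (3-methylene-2,3-dihydrofuran). Compound 21 acts as an ene donor toward the C2 aldehyde of trienal 16 and becomes aromatic as the bond forms.
3. 16 comes from a C5–C6 allyl–alkenyl Suzuki coupling of dienylboronate 10 with bromo acetate 13, then methanolysis and MnO2 oxidation. 10 comes from a C10–C11 copper-catalysed coupling of a furan-3-ylmethyl Grignard reagent with an enynyl bromide, then hydroboration.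
4. 21 comes from reductive transposition of furan-3-carbaldehyde tosylhydrazone 18.
5. No ring is constructed. Both furans are bought; ring A is carried as the dihydrofuran and regains aromaticity in the key step.

Key step: step 14

Remark on the chemistry: the chain is numbered C1 (CH2 on ring A) to C11 (CH2 on ring B). (S)-BINOL is assumed to be the ligand hand that gives the 2S carbinol, by analogy with titanium BINOLate additions to aldehydes. This is to be checked on 3-methylbut-2-enal (ester analysis of the model carbinol) before the trienal is committed, and the antipodal ligand is used if the model says so.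

**Route**

Step 1
Reactants: 1 furan-3-ylmethanol
Product: 2 3-(chloromethyl)furan
Conditions: MsCl, LiCl, 2,4,6-collidine, DMF, 0 °C
Reagents that add atoms: lithium chloride, [Li+].[Cl-]
Why: Collington–Meyers chlorination, in which the mesylate formed in the flask is displaced by chloride (SN2) under buffered, non-acidic conditions that the acid-sensitive furan should tolerate; the labile chloride is to be used at once.

Step 2
Reactants: 3 (E)-3-methylpent-2-en-4-yn-1-ol
Product: 5 (E)-3-methyl-5-(trimethylsilyl)pent-2-en-4-yn-1-ol, via bis-silylated enynol 4 (not isolated)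
Conditions: n-BuLi (2.2 equiv), THF, −78 °C; TMSCl (2.3 equiv), −78 °C → rt; then 1 M HCl, rt
Reagents that add atoms: chlorotrimethylsilane, C[Si](C)(C)Cl
Why: Double deprotonation and silylation of the alkoxide/acetylide followed by selective acid hydrolysis of the weaker O–Si bond caps the acidic alkyne C–H (needed for step 4) without touching the E alkene.

Step 3
Reactants: 5 (E)-3-methyl-5-(trimethylsilyl)pent-2-en-4-yn-1-ol
Product: 6 [(E)-5-bromo-3-methylpent-3-en-1-yn-1-yl]trimethylsilane
Conditions: CBr4, PPh3, CH2Cl2, 0 °C
Reagents that add atoms: carbon tetrabromide, BrC(Br)(Br)Br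
Why: Appel bromination of a primary allylic alcohol proceeds by SN2 displacement of the oxyphosphonium under neutral conditions, so the alkene geometry and the alkynylsilane should be kept.

Step 4
Reactants: 2 3-(chloromethyl)furan; 6 [(E)-5-bromo-3-methylpent-3-en-1-yn-1-yl]trimethylsilane
Product: 8 [(E)-6-(furan-3-yl)-3-methylhex-3-en-1-yn-1-yl]trimethylsilane, via furan-3-ylmethylmagnesium chloride 7 (not isolated)
Conditions: 2, Mg turnings, THF, 0 °C (slow addition, dilute); then 6, Li2CuCl4 (3 mol%), THF, −20 → 0 °C
Reagents that add atoms: none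
Why: Copper-catalysed (Kochi-type) coupling of a hetero-benzylic Grignard reagent with a primary allylic bromide joins C10 to C11 at the unsubstituted carbon with retention of the E alkene, and the silyl cap keeps the Grignard reagent from being quenched by the alkyne.

Step 5
Reactants: 8 [(E)-6-(furan-3-yl)-3-methylhex-3-en-1-yn-1-yl]trimethylsilane
Product: 9 3-[(E)-4-methylhex-3-en-5-yn-1-yl]furan
Conditions: K2CO3, MeOH, rt
Reagents that add atoms: none
Why: Methoxide-mediated protodesilylation cleaves only the C(sp)–Si bond and leaves the furan and the trisubstituted alkene untouched.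

Step 6
Reactants: 9 3-[(E)-4-methylhex-3-en-5-yn-1-yl]furan
Product: 10 2-[(1E,3E)-6-(furan-3-yl)-3-methylhexa-1,3-dien-1-yl]-4,4,5,5-tetramethyl-1,3,2-dioxaborolane
Conditions: HBpin, Cp2Zr(H)Cl (10 mol%), Et3N (10 mol%), CH2Cl2, rt
Reagents that add atoms: pinacolborane, CC1(C)OBOC1(C)C
Why: Zirconium-catalysed hydroboration of a terminal alkyne is a syn, anti-Markovnikov addition that places boron on the terminal carbon and gives the (E)-alkenylboronate (the future C6=C7 geometry), while the hindered trisubstituted alkene should not react.

Step 7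
Reactants: 11 prenyl acetate (3-methylbut-2-en-1-yl acetate)
Product: 12 (E)-4-hydroxy-3-methylbut-2-en-1-yl acetate
Conditions: SeO2 (0.3 equiv), t-BuOOH, salicylic acid (cat.), CH2Cl2, rt
Reagents that add atoms: tert-butyl hydroperoxide, CC(C)(C)OO (terminal oxidant; the oxygen is passed on through selenium dioxide, O=[Se]=O)
Why: Selenium dioxide allylic oxidation (ene reaction then [2,3]-sigmatropic shift) hydroxylates the methyl group trans to the acetoxymethyl arm of a gem-dimethyl alkene, which sets the future 3E geometry; any over-oxidised enal should be separable by chromatography.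

Step 8
Reactants: 12 (E)-4-hydroxy-3-methylbut-2-en-1-yl acetate
Product: 13 (E)-4-bromo-3-methylbut-2-en-1-yl acetate
Conditions: CBr4, PPh3, CH2Cl2, −20 → 0 °C
Reagents that add atoms: carbon tetrabromide, BrC(Br)(Br)Br
Why: Appel bromination converts the primary allylic alcohol to the bromide by SN2 under neutral conditions, so the acetate and the E geometry should persist.

Step 9
Reactants: 10 2-[(1E,3E)-6-(furan-3-yl)-3-methylhexa-1,3-dien-1-yl]-4,4,5,5-tetramethyl-1,3,2-dioxaborolane; 13 (E)-4-bromo-3-methylbut-2-en-1-yl acetate
Product: 14 (2E,5E,7E)-10-(furan-3-yl)-3,7-dimethyldeca-2,5,7-trien-1-yl acetate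
Conditions: Pd(PPh3)4 (5 mol%), K3PO4 (aq.), THF, degassed, rt → 40 °C
Reagents that add atoms: none
Why: Suzuki–Miyaura allyl–alkenyl coupling, in which zerovalent palladium adds to the allylic bromide far faster than to the allylic acetate, the alkenylboronate transmetalates with retention, and reductive elimination at the unsubstituted CH2 terminus of the syn π-allyl forms C5–C6 as the linear skipped triene with all three alkene geometries kept.

Step 10
Reactants: 14 (2E,5E,7E)-10-(furan-3-yl)-3,7-dimethyldeca-2,5,7-trien-1-yl acetate
Product: 15 (2E,5E,7E)-10-(furan-3-yl)-3,7-dimethyldeca-2,5,7-trien-1-ol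
Conditions: K2CO3, MeOH, 0 °C → rt
Reagents that add atoms: none
Why: Base-catalysed transesterification frees the allylic alcohol at a stage where no carbonyl group acidifies the doubly allylic C5 methylene, so the skipped triene should not move.

Step 11
Reactants: 15 (2E,5E,7E)-10-(furan-3-yl)-3,7-dimethyldeca-2,5,7-trien-1-ol
Product: 16 (2E,5E,7E)-10-(furan-3-yl)-3,7-dimethyldeca-2,5,7-trienal
Conditions: MnO2 (activated, excess), CH2Cl2, rt
Reagents that add atoms: none
Why: Heterogeneous MnO2 oxidation is selective for allylic alcohols and runs under neutral conditions, which should give the E enal without isomerising the enal alkene or the skipped triene; the aldehyde is to be used promptly.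

Step 12
Reactants: 17 furan-3-carbaldehyde
Product: 18 N'-[(E)-furan-3-ylmethylidene]-4-methylbenzenesulfonohydrazide
Conditions: TsNHNH2, MeOH, rt
Reagents that add atoms: p-toluenesulfonyl hydrazide, Cc1ccc(cc1)S(=O)(=O)NN
Why: Condensation of an aromatic aldehyde with tosylhydrazide gives the crystalline tosylhydrazone without acid that could harm the furan.

Step 13
Reactants: 18 N'-[(E)-furan-3-ylmethylidene]-4-methylbenzenesulfonohydrazide
Product: 21 3-methylene-2,3-dihydrofuran, via N-boryl tosylhydrazine 19 (not isolated), via furan-3-ylmethyldiazene 20 (not isolated)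
Conditions: catecholborane, CH2Cl2, 0 °C; NaOAc·3H2O, rt → 40 °C; cold aq. NaHCO3 wash, vacuum transfer; kept as a cold dilute CH2Cl2 solution, assayed against an internal standard and used the same day
Reagents that add atoms: none
Why: Catecholborane reduction of a conjugated tosylhydrazone with alkene transposition: hydride adds to C=N, acetate expels sulfinate to give the monoalkyl diazene, and its retro-ene loss of N2 delivers hydrogen to ring C2 and leaves the exocyclic C=CH2, so the isoaromatic donor forms under non-acidic conditions.

Step 14
Reactants: 16 (2E,5E,7E)-10-(furan-3-yl)-3,7-dimethyldeca-2,5,7-trienal; 21 3-methylene-2,3-dihydrofuran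
Product: 22 (2S,3E,6E,8E)-1,11-di(furan-3-yl)-4,8-dimethylundeca-3,6,8-trien-2-ol
Conditions: Ti(OiPr)4 (10 mol%), (S)-BINOL (20 mol%), 4 Å MS, CH2Cl2, rt (catalyst ageing); then 16, then 21 (2 equiv, cold solution, slow addition), −20 → 0 °C; pH 7 buffer quench
Reagents that add atoms: none
Why: Proposed new method: the tetravalent titanium BINOLate binds the aldehyde oxygen of 16 and the exocyclic CH2 of 21 attacks C2 through a six-membered ene transition state (or its stepwise oxocarbenium equivalent) while a hydrogen of the ring O–CH2 passes to the carbonyl oxygen, so the C1–C2 bond, the O–H bond and the aromatic sextet of ring A arise together. The closest known reaction types are the thermal and Lewis-acid carbonyl-ene reactions of this dihydrofuran with aldehydes and Ti(OiPr)4–BINOL catalysed carbonyl-ene and allylation reactions; an enantioselective version on a β,β-disubstituted skipped trienal is the untested part. No ring closes. The C2 stereocentre is set by the chiral titanium BINOLate, which shields one face of the coordinated enal; (S)-BINOL is proposed for the 2S carbinol and its sense is to be fixed beforehand on 3-methylbut-2-enal. The step needs 1,2- over 1,4-addition, which the fully substituted β-carbon C4 secures, and reaction of the donor in preference to the triene and ring B, which the aromatisation gain of the dienol-ether donor secures at −20 °C with a Lewis acid too mild to isomerise the skipped triene or protonate the furans. Excess donor offsets its competing tautomerisation to 3-methylfuran.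

Step 15
Reactants: 22 (2S,3E,6E,8E)-1,11-di(furan-3-yl)-4,8-dimethylundeca-3,6,8-trien-2-ol
Product: 23 (2S,3E,6E,8E)-1,11-di(furan-3-yl)-4,8-dimethylundeca-3,6,8-trien-2-yl acetate (CNP0230518.1)
Conditions: Ac2O, pyridine, DMAP (cat.), CH2Cl2, 0 °C → rt
Reagents that add atoms: acetic anhydride, CC(=O)OC(C)=O
Why: DMAP-catalysed O-acylation occurs at oxygen under basic conditions without breaking the C2–O bond, so the configuration is kept and the acid-labile allylic system is not ionised.

**Compound list**

1 | furan-3-ylmethanol | OCc1ccoc1 | starting material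
2 | 3-(chloromethyl)furan | ClCc1ccoc1 | intermediate
3 | (E)-3-methylpent-2-en-4-yn-1-ol | C#C/C(C)=C/CO | starting material
4 | trimethyl{[(E)-3-methyl-5-(trimethylsilyl)pent-2-en-4-yn-1-yl]oxy}silane | C[Si](C)(C)C#C/C(C)=C/CO[Si](C)(C)C | intermediate
5 | (E)-3-methyl-5-(trimethylsilyl)pent-2-en-4-yn-1-ol | C[Si](C)(C)C#C/C(C)=C/CO | intermediate
6 | [(E)-5-bromo-3-methylpent-3-en-1-yn-1-yl]trimethylsilane | C[Si](C)(C)C#C/C(C)=C/CBr | intermediate
7 | (furan-3-ylmethyl)magnesium chloride | Cl[Mg]Cc1ccoc1 | intermediate
8 | [(E)-6-(furan-3-yl)-3-methylhex-3-en-1-yn-1-yl]trimethylsilane | C[Si](C)(C)C#C/C(C)=C/CCc1ccoc1 | intermediate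
9 | 3-[(E)-4-methylhex-3-en-5-yn-1-yl]furan | C#C/C(C)=C/CCc1ccoc1 | intermediate
10 | 2-[(1E,3E)-6-(furan-3-yl)-3-methylhexa-1,3-dien-1-yl]-4,4,5,5-tetramethyl-1,3,2-dioxaborolane | CC1(C)OB(/C=C/C(C)=C/CCc2ccoc2)OC1(C)C | intermediate
11 | prenyl acetate (3-methylbut-2-en-1-yl acetate) | CC(C)=CCOC(C)=O | starting material
12 | (E)-4-hydroxy-3-methylbut-2-en-1-yl acetate | CC(=O)OC/C=C(\C)CO | intermediate
13 | (E)-4-bromo-3-methylbut-2-en-1-yl acetate | CC(=O)OC/C=C(\C)CBr | intermediate
14 | (2E,5E,7E)-10-(furan-3-yl)-3,7-dimethyldeca-2,5,7-trien-1-yl acetate | CC(=O)OC/C=C(\C)C/C=C/C(C)=C/CCc1ccoc1 | intermediate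
15 | (2E,5E,7E)-10-(furan-3-yl)-3,7-dimethyldeca-2,5,7-trien-1-ol | OC/C=C(\C)C/C=C/C(C)=C/CCc1ccoc1 | intermediate
16 | (2E,5E,7E)-10-(furan-3-yl)-3,7-dimethyldeca-2,5,7-trienal | O=C/C=C(\C)C/C=C/C(C)=C/CCc1ccoc1 | intermediate
17 | furan-3-carbaldehyde | O=Cc1ccoc1 | starting material
18 | N'-[(E)-furan-3-ylmethylidene]-4-methylbenzenesulfonohydrazide | Cc1ccc(cc1)S(=O)(=O)N/N=C/c1ccoc1 | intermediate
19 | N'-(1,3,2-benzodioxaborol-2-yl)-N'-(furan-3-ylmethyl)-4-methylbenzenesulfonohydrazide | Cc1ccc(cc1)S(=O)(=O)NN(Cc1ccoc1)B1Oc2ccccc2O1 | intermediate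
20 | (furan-3-ylmethyl)diazene | N=NCc1ccoc1 | intermediate
21 | 3-methylene-2,3-dihydrofuran | C=C1COC=C1 | intermediate
22 | (2S,3E,6E,8E)-1,11-di(furan-3-yl)-4,8-dimethylundeca-3,6,8-trien-2-ol | O[C@H](/C=C(\C)C/C=C/C(C)=C/CCc1ccoc1)Cc1ccoc1 | intermediate
23 | (2S,3E,6E,8E)-1,11-di(furan-3-yl)-4,8-dimethylundeca-3,6,8-trien-2-yl acetate | CC(=O)O[C@H](/C=C(\C)C/C=C/C(C)=C/CCc1ccoc1)Cc1ccoc1 | target

**Step count**

Total steps: 15. Longest linear sequence: 10 steps (steps 2, 3, 4, 5, 6, 9, 10, 11, 14, 15, from enynol 3).

**Steps most likely to fail**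

Step 14. The titanium BINOLate may discriminate the enal faces poorly. It may also turn over so slowly that the donor tautomerises or oligomerises before it is captured. The fallback gives up catalyst-controlled bond formation and sets the stereocentre by reagent-controlled reduction. It sets out from 16 and 21, which are combined in a carbonyl-ene reaction without chiral control (Ti(OiPr)4 with racemic BINOL, or thermally at higher concentration in CH2Cl2) to give racemic (3E,6E,8E)-1,11-di(furan-3-yl)-4,8-dimethylundeca-3,6,8-trien-2-ol F1. MnO2 in CH2Cl2 at rt should oxidise this allylic alcohol to (3E,6E,8E)-1,11-di(furan-3-yl)-4,8-dimethylundeca-3,6,8-trien-2-one F2. Corey–Bakshi–Shibata reduction of F2 with (R)-2-methyl-CBS-oxazaborolidine and catecholborane in toluene at −78 °C, the alkenyl arm acting as the large group, should give the 2S alcohol (sense to be confirmed by ester analysis). The fallback comes back to the route at 22.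

Step 13. Hydride addition to the hydrazone may be incomplete. The donor may also be lost to tautomerisation (to 3-methylfuran) or self-ene oligomerisation during the warm acetate-induced elimination and the aqueous wash. The fallback reaches the same diazene at low temperature without boron residues or water, and sets out from alcohol 1. Mitsunobu displacement with 2-nitrobenzenesulfonylhydrazide (PPh3, DEAD, toluene, −30 °C) should give 1-(furan-3-ylmethyl)-1-(2-nitrophenylsulfonyl)hydrazine F3. On warming to 0 °C, F3 loses the sulfinic acid to give diazene 20, whose retro-ene loss of N2 gives the donor (reductive transposition of an alcohol through a monoalkyl diazene). The toluene solution is vacuum-transferred, and the fallback comes back to the route at 21.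

Step 4. Grignard formation from the hetero-benzylic chloride may be eroded by Wurtz-type homocoupling. The coupling may also go astray by bonding through ring carbon C2 or by allylic transposition along the enyne. The fallback replaces the Grignard reagent by a sulfone-stabilised carbanion and sets out from 2 and 6. Chloride 2 with PhSO2Na in DMF at rt should give 3-[(phenylsulfonyl)methyl]furan F4. Deprotonation of F4 (n-BuLi, THF, −78 °C) and SN2 alkylation with bromide 6 should give [(E)-6-(furan-3-yl)-3-methyl-6-(phenylsulfonyl)hex-3-en-1-yn-1-yl]trimethylsilane F5. Reductive desulfonylation of F5 with Na(Hg) and Na2HPO4 in MeOH–THF at −20 °C is expected to remove the alkynylsilane as well in the methanolic medium, so the fallback comes back to the route at 9 (if the silane survives, step 5 follows as written).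

**Further compounds**

F1 | step 14 | racemic (3E,6E,8E)-1,11-di(furan-3-yl)-4,8-dimethylundeca-3,6,8-trien-2-ol | OC(/C=C(\C)C/C=C/C(C)=C/CCc1ccoc1)Cc1ccoc1
F2 | step 14 | (3E,6E,8E)-1,11-di(furan-3-yl)-4,8-dimethylundeca-3,6,8-trien-2-one | O=C(/C=C(\C)C/C=C/C(C)=C/CCc1ccoc1)Cc1ccoc1
F3 | step 13 | 1-(furan-3-ylmethyl)-1-(2-nitrophenylsulfonyl)hydrazine | NN(Cc1ccoc1)S(=O)(=O)c1ccccc1[N+](=O)[O-]
F4 | step 4 | 3-[(phenylsulfonyl)methyl]furan | O=S(=O)(Cc1ccoc1)c1ccccc1
F5 | step 4 | racemic [(E)-6-(furan-3-yl)-3-methyl-6-(phenylsulfonyl)hex-3-en-1-yn-1-yl]trimethylsilane | C[Si](C)(C)C#C/C(C)=C/CC(c1ccoc1)S(=O)(=O)c1ccccc1
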